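The α‑methylene‑γ‑butyrolactone is closed last, with CO2 supplying C12 and the ring oxygen. In that ring C11 is a latent vinyl anion (a 2‑chloroalkene) and C8 a latent electrophile (a secondary mesylate), 1,3‑related through C7. One operation, nickel‑catalysed reductive carboxylation followed by 5‑exo‑tet displacement, forms C11–C12 and O–C8 and inverts C8 to give the trans‑fused lactone on the finished ten‑membered ring. The precursor, a macrocyclic chloroalkene mesylate, comes from nerol (C1–C6, Sharpless epoxide), an Evans aldol (C6–C7), a 2‑bromoallylation (C8–C9) and a Nozaki–Hiyama–Kishi ring closure (C1–C10).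

Key step: step 16

Remark on numbering: germacrane numbering is used throughout. Ring carbons are C1 (carbinol), C2, C3, C4/C5 (epoxide, C15 methyl on C4), C6 (angelate), C7, C8 (lactone oxygen), C9 and C10 (C14 methylidene). C11 is the alkene carbon α to the lactone carbonyl C12, and C13 is its methylidene.
Assumption: the (R,R)‑bis‑sulfonamide boron controller in step 10 is taken to deliver the 2‑bromoallyl group to the Re face of the aldehyde (accepted chair model); if the sense were opposite, the (S,S) antipode would be used.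

Step 1
Reactants: 1 nerol
Product: 2 (2S,3R)-2,3-epoxynerol
Conditions: Ti(OiPr)4 (cat.), L-(+)-diethyl tartrate (cat.), t-BuOOH, 4 Å MS, CH2Cl2, −20 °C
Reagents that add atoms: tert-butyl hydroperoxide CC(C)(C)OO
Why: Katsuki–Sharpless asymmetric epoxidation; the titanium tartrate binds the allylic hydroxyl and delivers oxygen to one face of the Z‑trisubstituted C4=C5 alkene only (the remote prenyl alkene is untouched), L-(+)-tartrate setting C4 (R) and C5 (S) as the cis‑epoxide.

Step 2
Reactants: 2 (2S,3R)-2,3-epoxynerol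
Product: 3 (2R,3R)-3-methyl-3-(4-methylpent-3-en-1-yl)oxirane-2-carbaldehyde
Conditions: Dess–Martin periodinane, NaHCO3, CH2Cl2, 0 °C to rt
Reagents that add atoms: none
Why: Dess–Martin oxidation under buffered conditions should convert the primary alcohol to the α,β‑epoxy aldehyde without opening the epoxide or epimerising C5.

Step 3
Reactants: 4 buta-2,3-dienoic acid
Product: 5 3-chlorobut-3-enoic acid
Conditions: LiCl, AcOH, 80 °C
Reagents that add atoms: lithium chloride [Li+].[Cl-]
Why: hydrohalogenation of a 2,3‑allenoic acid; chloride adds in conjugate fashion to the central allene carbon and the dienolate is protonated at C2, which should give the β‑chloro‑β,γ‑unsaturated acid.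

Step 4
Reactants: 5 3-chlorobut-3-enoic acid; 6 (S)-4-benzyloxazolidin-2-one
Product: 8 (S)-4-benzyl-3-(3-chlorobut-3-enoyl)oxazolidin-2-one, via mixed pivalic anhydride 7 (not isolated)
Conditions: PivCl, Et3N, THF, −20 °C; then 6, LiCl, −20 °C to rt
Reagents that add atoms: none
Why: N‑acylation of the Evans auxiliary through the mixed anhydride with LiCl/Et3N activation, mild enough to keep the double bond out of conjugation.

Step 5
Reactants: 8 (S)-4-benzyl-3-(3-chlorobut-3-enoyl)oxazolidin-2-one; 3 (2R,3R)-3-methyl-3-(4-methylpent-3-en-1-yl)oxirane-2-carbaldehyde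
Product: 10 (S)-4-benzyl-3-[(2S,3S)-2-(1-chloroethenyl)-3-hydroxy-3-[(2S,3R)-3-methyl-3-(4-methylpent-3-en-1-yl)oxiran-2-yl]propanoyl]oxazolidin-2-one, via (Z)-dibutylboron enolate 9 (not isolated)
Conditions: Bu2BOTf, iPr2NEt, CH2Cl2, −78 to 0 °C; then 3, −78 to 0 °C; pH 7 buffer, MeOH, H2O2, 0 °C
Reagents that add atoms: none
Why: Evans syn‑aldol; the (Z)‑boron enolate reacts at its α‑carbon through a Zimmerman–Traxler chair with the benzyl group of the auxiliary shielding one face, which should set C6 (S) and C7 together under reagent control, in the same sense as the Felkin preference of the epoxy aldehyde.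

Step 6
Reactants: 10 aldol adduct
Product: 11 (S)-4-benzyl-3-[(2S,3S)-2-(1-chloroethenyl)-3-[(2S,3R)-3-methyl-3-(4-methylpent-3-en-1-yl)oxiran-2-yl]-3-(triethylsilyloxy)propanoyl]oxazolidin-2-one
Conditions: TESCl, imidazole, DMF, 0 °C to rt
Reagents that add atoms: chlorotriethylsilane CC[Si](Cl)(CC)CC
Why: silylation of the C6 hydroxyl blocks retro‑aldol and β‑elimination pathways during the C8 oxidation‑state changes that follow.

Step 7
Reactants: 11 TES ether imide
Product: 12 (2R,3S)-2-(1-chloroethenyl)-3-[(2S,3R)-3-methyl-3-(4-methylpent-3-en-1-yl)oxiran-2-yl]-3-(triethylsilyloxy)propan-1-ol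
Conditions: LiBH4, MeOH, THF, 0 °C
Reagents that add atoms: none
Why: reductive cleavage of the N‑acyl oxazolidinone by borohydride should give the C8 primary alcohol and return the auxiliary, with the epoxide and chloroalkene inert at 0 °C.

Step 8
Reactants: 12 primary alcohol
Product: 13 (2S,3S)-2-(1-chloroethenyl)-3-[(2S,3R)-3-methyl-3-(4-methylpent-3-en-1-yl)oxiran-2-yl]-3-(triethylsilyloxy)propanal
Conditions: Dess–Martin periodinane, NaHCO3, CH2Cl2, 0 °C; used crude
Reagents that add atoms: none
Why: buffered Dess–Martin oxidation gives the C8 aldehyde without base, so the C7 stereocentre (allylic and α to the carbonyl) should survive if the aldehyde is used at once.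

Step 9
Reactants: 14 2,3-dibromopropene
Product: 15 tributyl(2-bromoprop-2-en-1-yl)stannane
Conditions: Zn dust, Bu3SnCl, THF/sat. aq NH4Cl, rt
Reagents that add atoms: tributyltin chloride CCCC[Sn](Cl)(CCCC)CCCC
Why: aqueous zinc Barbier stannylation; zinc inserts into the allylic C–Br bond only and the allylzinc is trapped by the tin chloride, leaving the vinylic bromide untouched.

Step 10
Reactants: 13 aldehyde; 15 tributyl(2-bromoprop-2-en-1-yl)stannane
Product: 17 (4R,5R)-2-bromo-6-chloro-5-{(S)-[(2S,3R)-3-methyl-3-(4-methylpent-3-en-1-yl)oxiran-2-yl](triethylsilyloxy)methyl}hepta-1,6-dien-4-ol, via B-(2-bromoallyl)diazaborolidine 16 (not isolated)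
Conditions: (R,R)-TsNHCH(Ph)CH(Ph)NHTs, BBr3, CH2Cl2, 0 °C to rt; 15, rt; then 13, −78 °C
Reagents that add atoms: none
Why: Corey enantioselective allylation; tin‑to‑boron exchange gives the chiral B‑(2‑bromoallyl) reagent, which adds through a closed chair to the Re face of the aldehyde under reagent control, setting C8 (R) with its hydroxyl anti to the C6 oxygen and placing the C10 bromoalkene.

Step 11
Reactants: 17 homoallylic alcohol
Product: 18 (4R,5S)-2-bromo-6-chloro-5-{(S)-[(2S,3R)-3-methyl-3-(4-methylpent-3-en-1-yl)oxiran-2-yl](triethylsilyloxy)methyl}hepta-1,6-dien-4-yl methanesulfonate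
Conditions: MsCl, Et3N, CH2Cl2, 0 °C
Reagents that add atoms: methanesulfonyl chloride CS(=O)(=O)Cl
Why: sulfonylation of the only free hydroxyl turns C8 into the electrophile for the final lactonisation, with retention at C8.

Step 12
Reactants: 18 mesylate
Product: 19 (4R,5S)-2-bromo-6-chloro-5-{(S)-hydroxy[(2S,3R)-3-methyl-3-(4-methylpent-3-en-1-yl)oxiran-2-yl]methyl}hepta-1,6-dien-4-yl methanesulfonate
Conditions: HF·pyridine, pyridine, THF, 0 °C
Reagents that add atoms: none
Why: buffered fluoride cleaves the secondary triethylsilyl ether while the mesylate, the trisubstituted epoxide and the haloalkenes should remain intact.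

Step 13
Reactants: 19 hydroxy mesylate; 20 angelic acid
Product: 22 (1S,2S,3R)-5-bromo-2-(1-chloroethenyl)-3-(methanesulfonyloxy)-1-[(2S,3R)-3-methyl-3-(4-methylpent-3-en-1-yl)oxiran-2-yl]hex-5-en-1-yl (2Z)-2-methylbut-2-enoate, via angelic 2,4,6-trichlorobenzoic anhydride 21 (not isolated)
Conditions: 2,4,6-trichlorobenzoyl chloride, Et3N, toluene, rt; then 19, 75 °C
Reagents that add atoms: none
Why: Yamaguchi‑type esterification through the mixed anhydride without nucleophilic catalyst, the protocol that acylates hindered secondary alcohols with angelic acid without Z‑to‑E isomerisation to the tiglate.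

Step 14
Reactants: 22 angelate
Product: 23 (1S,2S,3R)-5-bromo-2-(1-chloroethenyl)-3-(methanesulfonyloxy)-1-[(2S,3R)-3-methyl-3-(3-oxopropyl)oxiran-2-yl]hex-5-en-1-yl (2Z)-2-methylbut-2-enoate
Conditions: OsO4 (cat.), NaIO4, 2,6-lutidine, dioxane/H2O, rt
Reagents that add atoms: sodium periodate [Na+].[O-]I(=O)(=O)=O
Why: Lemieux–Johnson cleavage; osmium tetroxide should select the electron‑rich trisubstituted prenyl alkene over the conjugated angelate and the two 2‑haloalkenes, and periodate cleaves the diol to the C1 aldehyde.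

Step 15
Reactants: 23 aldehyde
Product: 24 (1S,4R,5S,6S,7S,8R)-7-(1-chloroethenyl)-4,5-epoxy-1-hydroxy-8-(methanesulfonyloxy)-4-methyl-10-methylidenecyclodecan-6-yl (2Z)-2-methylbut-2-enoate
Conditions: CrCl2 (excess), NiCl2 (cat.), degassed DMSO, rt, high dilution (slow addition)
Reagents that add atoms: none
Why: Nozaki–Hiyama–Kishi reaction; nickel inserts into the C10–Br bond only (the alkenyl chloride and the mesylate are inert), and the alkenylchromium adds to the C1 aldehyde to close the ten‑membered ring as the 2‑methylidene carbinol, with C1 set by macrocyclic substrate control; the (1S) epimer is expected from addition to the outward‑facing carbonyl face, but this is the least secure stereocentre of the route.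

Step 16
Reactants: 24 macrocyclic chloroalkene mesylate
Product: 26 CNP0104965.1 (1S,4R,5S,6S,7R,8S)-6-angeloyloxy-4,5-epoxy-1-hydroxygermacra-10(14),11(13)-dien-12,8-olide, via C12 carboxylate 25 (not isolated)
Conditions: NiCl2(PPh3)2 (cat.), PPh3, Mn powder, Et4NI (cat.), CO2 (1 atm), DMI, 25 °C; then 50 °C
Reagents that add atoms: carbon dioxide O=C=O
Why: Ni(0), generated by manganese, inserts into the C11–Cl bond, and after one‑electron reduction the alkenylnickel adds to CO2 to form the C11–C12 bond; the C12 carboxylate 25 then attacks C8 from the rear and expels the mesylate, forming the O–C8 bond. The closest known reaction types are the nickel‑catalysed reductive carboxylation of alkenyl chlorides with CO2 and the invertive lactonisation of γ‑sulfonyloxy carboxylates. The one ring closed is the γ‑lactone O–C12–C11–C7–C8, by 5‑exo‑tet substitution. The only stereocentre changed is C8, which is inverted from (R) to (S) by the SN2 step, so its configuration is dictated by the mesylate set in steps 10 and 11 and the lactone becomes trans‑fused to C7. The step needs nickel insertion at the C(sp2)–Cl bond rather than at the secondary mesylate or the allylic C1–O bond, which the phosphine‑ligated catalyst at 25 °C should secure because neither C(sp3)–O bond is ionised under these conditions. It also needs substitution over E2, which the weakly basic intramolecular carboxylate and the five‑membered transition state favour, and C6 cannot compete as an electrophile because it is already acylated.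

Compound list
1 | nerol, (2Z)-3,7-dimethylocta-2,6-dien-1-ol | CC(C)=CCC/C(C)=C\CO | starting material
2 | (2S,3R)-2,3-epoxynerol | CC(C)=CCC[C@@]1(C)O[C@H]1CO | intermediate
3 | (2R,3R)-3-methyl-3-(4-methylpent-3-en-1-yl)oxirane-2-carbaldehyde | CC(C)=CCC[C@@]1(C)O[C@H]1C=O | intermediate
4 | buta-2,3-dienoic acid | C=C=CC(=O)O | starting material
5 | 3-chlorobut-3-enoic acid | C=C(Cl)CC(=O)O | intermediate
6 | (S)-4-benzyloxazolidin-2-one | O=C1N[C@@H](Cc2ccccc2)CO1 | starting material
7 | 3-chlorobut-3-enoic pivalic anhydride | C=C(Cl)CC(=O)OC(=O)C(C)(C)C | intermediate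
8 | (S)-4-benzyl-3-(3-chlorobut-3-enoyl)oxazolidin-2-one | C=C(Cl)CC(=O)N1[C@@H](Cc2ccccc2)COC1=O | intermediate
9 | (Z)-dibutylboron enolate of 8 | C=C(Cl)/C=C(\OB(CCCC)CCCC)N1[C@@H](Cc2ccccc2)COC1=O | intermediate
10 | syn-aldol adduct (C6 S, C7 S) | CC(C)=CCC[C@@]1(C)O[C@H]1[C@@H](O)[C@H](C(Cl)=C)C(=O)N1[C@@H](Cc2ccccc2)COC1=O | intermediate
11 | C6 triethylsilyl ether of 10 | CC(C)=CCC[C@@]1(C)O[C@H]1[C@@H](O[Si](CC)(CC)CC)[C@H](C(Cl)=C)C(=O)N1[C@@H](Cc2ccccc2)COC1=O | intermediate
12 | (2R,3S)-2-(1-chloroethenyl)-3-[(2S,3R)-3-methyl-3-(4-methylpent-3-en-1-yl)oxiran-2-yl]-3-(triethylsilyloxy)propan-1-ol | CC(C)=CCC[C@@]1(C)O[C@H]1[C@@H](O[Si](CC)(CC)CC)[C@H](C(Cl)=C)CO | intermediate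
13 | (2S,3S)-2-(1-chloroethenyl)-3-[(2S,3R)-3-methyl-3-(4-methylpent-3-en-1-yl)oxiran-2-yl]-3-(triethylsilyloxy)propanal | CC(C)=CCC[C@@]1(C)O[C@H]1[C@@H](O[Si](CC)(CC)CC)[C@H](C(Cl)=C)C=O | intermediate
14 | 2,3-dibromopropene | C=C(Br)CBr | starting material
15 | tributyl(2-bromoprop-2-en-1-yl)stannane | C=C(Br)C[Sn](CCCC)(CCCC)CCCC | intermediate
16 | (4R,5R)-2-(2-bromoprop-2-en-1-yl)-4,5-diphenyl-1,3-ditosyl-1,3,2-diazaborolidine | C=C(Br)CB1N(S(=O)(=O)c2ccc(C)cc2)[C@H](c2ccccc2)[C@@H](c2ccccc2)N1S(=O)(=O)c1ccc(C)cc1 | intermediate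
17 | C8 (R) homoallylic alcohol, C6 TES ether | CC(C)=CCC[C@@]1(C)O[C@H]1[C@@H](O[Si](CC)(CC)CC)[C@H](C(Cl)=C)[C@H](O)CC(Br)=C | intermediate
18 | C8 mesylate, C6 TES ether | CC(C)=CCC[C@@]1(C)O[C@H]1[C@@H](O[Si](CC)(CC)CC)[C@H](C(Cl)=C)[C@H](OS(C)(=O)=O)CC(Br)=C | intermediate
19 | C8 mesylate, C6 alcohol | CC(C)=CCC[C@@]1(C)O[C@H]1[C@@H](O)[C@H](C(Cl)=C)[C@H](OS(C)(=O)=O)CC(Br)=C | intermediate
20 | angelic acid, (2Z)-2-methylbut-2-enoic acid | C/C=C(/C)C(=O)O | starting material
21 | angelic 2,4,6-trichlorobenzoic anhydride | C/C=C(/C)C(=O)OC(=O)c1c(Cl)cc(Cl)cc1Cl | intermediate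
22 | C6 angelate, C8 mesylate, prenyl chain | CC(C)=CCC[C@@]1(C)O[C@H]1[C@@H](OC(=O)/C(C)=C\C)[C@H](C(Cl)=C)[C@H](OS(C)(=O)=O)CC(Br)=C | intermediate
23 | C1 aldehyde (seco precursor) | O=CCC[C@@]1(C)O[C@H]1[C@@H](OC(=O)/C(C)=C\C)[C@H](C(Cl)=C)[C@H](OS(C)(=O)=O)CC(Br)=C | intermediate
24 | (1S,4R,5S,6S,7S,8R) macrocyclic chloroalkene mesylate | C=C(Cl)[C@@H]1[C@H](OS(C)(=O)=O)CC(=C)[C@@H](O)CC[C@@]2(C)O[C@H]2[C@H]1OC(=O)/C(C)=C\C | intermediate
25 | C12 carboxylate of the macrocycle | C=C(C(=O)[O-])[C@@H]1[C@H](OS(C)(=O)=O)CC(=C)[C@@H](O)CC[C@@]2(C)O[C@H]2[C@H]1OC(=O)/C(C)=C\C | intermediate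
26 | CNP0104965.1 | C=C1C(=O)O[C@H]2CC(=C)[C@@H](O)CC[C@@]3(C)O[C@H]3[C@@H](OC(=O)/C(C)=C\C)[C@H]12 | target

Total step count: 16. Longest linear sequence: 13 steps (1, 2, 5–8, 10–16, from nerol).

Steps most likely to fail

Step 16. The carboxylation may be diverted by nickel insertion into the allylic C1–O or the C8–O bond, by protodechlorination, by elimination of the mesylate before ring closure, or by iodide‑mediated epimerisation at C8. The fallback separates metalation from carboxylation and avoids low‑valent nickel and manganese. It sets out from 24, which would be converted by Miyaura borylation (Pd2(dba)3, XPhos, B2pin2, KOAc, dioxane, 80 °C) into the C11 pinacol boronate F1. F1 would then be carboxylated by copper‑catalysed transmetalation and CO2 insertion ([(IPr)CuCl], CsF, CO2 1 atm, DMF, 70 °C). The caesium carboxylate should close the lactone by the same invertive displacement, and the route is rejoined at 26.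

Step 15. The ring closure may show poor facial selectivity at C1 and compete with intermolecular coupling. The fallback replaces substrate control by reagent control: the C1 epimer mixture of 24 would be oxidised (Dess–Martin periodinane, NaHCO3, CH2Cl2) to the cross‑conjugated enone F2. F2 would be reduced with (R)-Me-CBS and catecholborane (toluene, −78 °C), the alkenyl side acting as the large group, to return to 24 as the (1S) alcohol.

Step 10. The aldehyde 13 may enolise (loss of the C7 configuration, migration of the double bond into conjugation), and reagent control may be incomplete against the α‑stereocentre. The fallback sets C8 by reduction instead of by C–C bond formation. It sets out from 13, which would be treated with indium and 2,3-dibromopropene 14 in THF/H2O to give 17 together with its C8 epimer F3. The mixture would be oxidised (Dess–Martin periodinane) to the ketone F4 and reduced with (S)-Me-CBS and catecholborane to come back to the route at 17.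

Further compounds
F1 | step 16 | C11 pinacol boronate of the macrocyclic mesylate | C=C(B1OC(C)(C)C(C)(C)O1)[C@@H]1[C@H](OS(C)(=O)=O)CC(=C)[C@@H](O)CC[C@@]2(C)O[C@H]2[C@H]1OC(=O)/C(C)=C\C
F2 | step 15 | C1 ketone (enone) of the macrocycle | C=C(Cl)[C@@H]1[C@H](OS(C)(=O)=O)CC(=C)C(=O)CC[C@@]2(C)O[C@H]2[C@H]1OC(=O)/C(C)=C\C
F3 | step 10 | C8 (S) epimer of 17 | CC(C)=CCC[C@@]1(C)O[C@H]1[C@@H](O[Si](CC)(CC)CC)[C@H](C(Cl)=C)[C@@H](O)CC(Br)=C
F4 | step 10 | C8 ketone | CC(C)=CCC[C@@]1(C)O[C@H]1[C@@H](O[Si](CC)(CC)CC)[C@H](C(Cl)=C)C(=O)CC(Br)=C
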